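## Retrosynthetic overview

- Last bond: the benzylic ester C–O, formed together with the α-methyl stereocentre by catalyst-controlled ring opening of a racemic (Z)-hexylidene(methyl)succinic anhydride with the (S)-dihydrobenzofuranylmethanol.
- Anhydride: from the Z-diester; the methyl group comes from ester-enolate alkylation, the Z-alkene from a diaryl-phosphonate (Ando-type) Horner–Wadsworth–Emmons olefination of hexanal.
- Alcohol: ester reduction ⇐ dehydration of a hydroxyisopropyl group ⇐ 5-exo phenoxide opening of an (R)-epoxide ⇐ Shi epoxidation of an ortho-prenylphenol (first stereocentre) ⇐ methyl 4-hydroxybenzoate + prenyl bromide.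
- Rings: the benzene ring is bought; the dihydrofuran ring is closed first (epoxide opening); the anhydride ring is made late and opened again in the last step.

Assumption: the SMILES is read as 2S at the dihydrobenzofuran carbon, R at the α-methyl carbon and Z at the alkene (pentyl cis to the free CO2H), and the route is built for exactly this isomer.

## Route

Step 1
Reactants: 1 methyl 4-hydroxybenzoate; 2 1-bromo-3-methylbut-2-ene (prenyl bromide)
Product: 3 methyl 4-hydroxy-3-(3-methylbut-2-en-1-yl)benzoate
Conditions: NaH (1.05 equiv), toluene, 0 °C to 40 °C, 16 h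
Reagents that add atoms: none
Why: The sodium phenoxide, held as a tight ion pair in non-polar toluene, is alkylated at the ortho carbon in preference to oxygen (para position blocked), the classical ortho C-prenylation of phenoxides; the yield is modest but the ester is untouched.

Step 2
Reactants: 3 methyl 4-hydroxy-3-(3-methylbut-2-en-1-yl)benzoate
Product: 4 methyl 4-[(tert-butyldimethylsilyl)oxy]-3-(3-methylbut-2-en-1-yl)benzoate
Conditions: TBSCl, imidazole, DMF, rt
Reagents that add atoms: tert-butyldimethylsilyl chloride, CC(C)(C)[Si](C)(C)Cl
Why: Standard imidazole-mediated O-silylation; it keeps the phenol from being oxidised and from opening the epoxide prematurely in the next step.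

Step 3
Reactants: 4 methyl 4-[(tert-butyldimethylsilyl)oxy]-3-(3-methylbut-2-en-1-yl)benzoate
Product: 5 methyl 4-[(tert-butyldimethylsilyl)oxy]-3-{[(2R)-3,3-dimethyloxiran-2-yl]methyl}benzoate
Conditions: 1,2:4,5-di-O-isopropylidene-β-D-erythro-2,3-hexodiulo-2,6-pyranose (D-fructose-derived Shi ketone, 30 mol %), Oxone (2KHSO5·KHSO4·K2SO4), K2CO3, Bu4NHSO4 (cat.), aq. Na2B4O7 buffer, MeCN/CH2(OMe)2, 0 °C
Reagents that add atoms: potassium peroxymonosulfate KHSO5 (active component of Oxone), [K+].[O-]S(=O)(=O)OO
Why: Shi asymmetric epoxidation: the chiral dioxirane formed from the ketone and KHSO5 transfers oxygen to one face of the trisubstituted alkene through a spiro transition state, giving the (R)-epoxide and setting the first stereocentre by organocatalysis.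

Step 4
Reactants: 5 methyl 4-[(tert-butyldimethylsilyl)oxy]-3-{[(2R)-3,3-dimethyloxiran-2-yl]methyl}benzoate
Product: 7 methyl (2S)-2-(2-hydroxypropan-2-yl)-2,3-dihydro-1-benzofuran-5-carboxylate, via phenol epoxide 6 (not isolated)
Conditions: Bu4NF (1.2 equiv), THF, 0 °C to rt
Reagents that add atoms: none
Why: Fluoride frees the phenoxide, which opens the epoxide at its less substituted carbon in a 5-exo-tet SN2 attack with inversion (R epoxide carbon becomes the S ring carbon), closing the dihydrofuran ring; basic conditions avoid the 6-endo chroman pathway.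

Step 5
Reactants: 7 methyl (2S)-2-(2-hydroxypropan-2-yl)-2,3-dihydro-1-benzofuran-5-carboxylate
Product: 8 methyl (2S)-2-(prop-1-en-2-yl)-2,3-dihydro-1-benzofuran-5-carboxylate
Conditions: methyl N-(triethylammoniosulfonyl)carbamate (Burgess reagent, 1.5 equiv), toluene, 70 °C
Reagents that add atoms: none
Why: Burgess dehydration: syn elimination from the tertiary sulfamate takes one of six methyl hydrogens in preference to the single hindered ring methine hydrogen, giving the isopropenyl group under neutral conditions that leave the C2–O stereocentre untouched.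

Step 6
Reactants: 8 methyl (2S)-2-(prop-1-en-2-yl)-2,3-dihydro-1-benzofuran-5-carboxylate
Product: 9 [(2S)-2-(prop-1-en-2-yl)-2,3-dihydro-1-benzofuran-5-yl]methanol
Conditions: i-Bu2AlH (2.5 equiv), CH2Cl2, −78 °C; aq. KNaC4H4O6 work-up
Reagents that add atoms: none
Why: Hydride reduction of the aryl ester to the benzylic alcohol at low temperature; the alkene and aryl ether are inert and the stereocentre is not involved (the product is a para-alkoxybenzyl alcohol and is kept away from acid).

Step 7
Reactants: 10 ethyl 2-(diphenoxyphosphoryl)acetate; 11 ethyl bromoacetate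
Product: 12 diethyl 2-(diphenoxyphosphoryl)butanedioate (racemic)
Conditions: NaH (1.0 equiv), THF/DMF, 0 °C to rt (10 in 1.3-fold excess)
Reagents that add atoms: none
Why: SN2 C-alkylation of the stabilised phosphonate carbanion by the α-bromo ester, the usual way α-substituted diaryl phosphonoacetates are made; the excess phosphonate limits dialkylation.

Step 8
Reactants: 12 diethyl 2-(diphenoxyphosphoryl)butanedioate; 13 hexanal
Product: 14 diethyl (2Z)-2-hexylidenebutanedioate
Conditions: NaH (1.0 equiv), THF, −78 °C to 0 °C
Reagents that add atoms: none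
Why: Horner–Wadsworth–Emmons olefination in its Ando form: the electron-poor diphenyl phosphonate makes elimination from the first-formed adduct faster than its equilibration, so the kinetic Z enoate (pentyl cis to the conjugated ester) is obtained.

Step 9
Reactants: 14 diethyl (2Z)-2-hexylidenebutanedioate
Product: 15 diethyl (2Z)-2-hexylidene-3-methylbutanedioate (racemic)
Conditions: LiN(i-Pr)2 (1.05 equiv, commercial solution), THF, −78 °C; MeI (1.5 equiv), −78 °C to −40 °C
Reagents that add atoms: iodomethane, CI
Why: Kinetic deprotonation at C3 (α to the saturated ester and allylic) gives a lithium dienolate that is methylated at its α-carbon (ester enolate alkylation); at −78 °C the dienolate keeps the Z alkene geometry.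

Step 10
Reactants: 15 diethyl (2Z)-2-hexylidene-3-methylbutanedioate
Product: 16 (2Z)-2-hexylidene-3-methylbutanedioic acid (racemic)
Conditions: LiOH·H2O (5 equiv), THF/H2O, rt to 40 °C; then cold 1 M HCl to pH 2
Reagents that add atoms: lithium hydroxide, [Li+].[OH-]
Why: Saponification: the unhindered saturated ester is cleaved first and its carboxylate then shields C3–H from deprotonation while the conjugated ester is hydrolysed, so neither the alkene position nor its Z geometry changes.

Step 11
Reactants: 16 (2Z)-2-hexylidene-3-methylbutanedioic acid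
Product: 17 (3Z)-3-hexylidene-4-methyloxolane-2,5-dione (racemic)
Conditions: DCC (1.05 equiv), CH2Cl2, 0 °C to rt; filtration, used directly
Reagents that add atoms: none
Why: Carbodiimide-mediated cyclodehydration of the 1,4-diacid to the five-membered anhydride under neutral, cold conditions that do not move the exocyclic double bond into the ring.

Step 12
Reactants: 9 [(2S)-2-(prop-1-en-2-yl)-2,3-dihydro-1-benzofuran-5-yl]methanol; 17 (3Z)-3-hexylidene-4-methyloxolane-2,5-dione (racemic, 2.0 equiv)
Product: 18 (2Z)-2-[(2R)-1-oxo-1-{[(2S)-2-(prop-1-en-2-yl)-2,3-dihydro-1-benzofuran-5-yl]methoxy}propan-2-yl]oct-2-enoic acid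
Conditions: hydroquinine anthraquinone-1,4-diyl diether, (DHQ)2AQN (30 mol %), dry Et2O, −20 °C, 48 h; cold 5 % aq. citric acid work-up; flash chromatography (unreacted 17 eluted first and recovered)
Reagents that add atoms: none
Why: Proposed new method: enantio- and regioselective alcoholysis of a racemic, configurationally labile 2-alkylidene-3-methylsuccinic anhydride under dynamic kinetic resolution. The quinuclidine nitrogen acts as a general base for the alcohol inside a chiral pocket that tells the two C3 enantiomers apart at the adjacent saturated carbonyl. The conjugated carbonyl is deactivated and shielded by the cis pentyl group, so the ester forms at C4 and the acid stays free at C1. The same amine racemises unreacted anhydride through its oxidofuranone dienolate, because C3–H is α to one carbonyl and vinylogous to the other. That dienolate prefers the Z geometry, since an E pentyl would clash with the in-plane C3 methyl, and the half-ester product is far less acidic and keeps its configuration. One equivalent of 17 is taken up by alcohol 9 and the second equivalent is left over, so the step still runs as a plain kinetic resolution if racemisation lags; the leftover anhydride is recovered and reused. The closest known reaction type is the modified-cinchona-alkaloid-catalysed alcoholytic (dynamic) kinetic resolution of N-carboxyanhydrides and 5-aryl-1,3-dioxolane-2,4-diones, and the parallel kinetic resolution of 2-substituted succinic anhydrides. The dihydroquinine series is chosen by spatial analogy with those cases to give 3R; this sense is a prediction, and the dihydroquinidine twin gives 3S if it proves reversed.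

## Compound list

1 | methyl 4-hydroxybenzoate | COC(=O)c1ccc(O)cc1 | starting material
2 | 1-bromo-3-methylbut-2-ene (prenyl bromide) | CC(C)=CCBr | starting material
3 | methyl 4-hydroxy-3-(3-methylbut-2-en-1-yl)benzoate | COC(=O)c1ccc(O)c(CC=C(C)C)c1 | intermediate
4 | methyl 4-[(tert-butyldimethylsilyl)oxy]-3-(3-methylbut-2-en-1-yl)benzoate | COC(=O)c1ccc(O[Si](C)(C)C(C)(C)C)c(CC=C(C)C)c1 | intermediate
5 | methyl 4-[(tert-butyldimethylsilyl)oxy]-3-{[(2R)-3,3-dimethyloxiran-2-yl]methyl}benzoate | COC(=O)c1ccc(O[Si](C)(C)C(C)(C)C)c(C[C@H]2OC2(C)C)c1 | intermediate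
6 | methyl 3-{[(2R)-3,3-dimethyloxiran-2-yl]methyl}-4-hydroxybenzoate (phenol epoxide; present as its tetrabutylammonium phenoxide; not isolated) | COC(=O)c1ccc(O)c(C[C@H]2OC2(C)C)c1 | intermediate
7 | methyl (2S)-2-(2-hydroxypropan-2-yl)-2,3-dihydro-1-benzofuran-5-carboxylate | CC(C)(O)[C@@H]1Cc2cc(C(=O)OC)ccc2O1 | intermediate
8 | methyl (2S)-2-(prop-1-en-2-yl)-2,3-dihydro-1-benzofuran-5-carboxylate | C=C(C)[C@@H]1Cc2cc(C(=O)OC)ccc2O1 | intermediate
9 | [(2S)-2-(prop-1-en-2-yl)-2,3-dihydro-1-benzofuran-5-yl]methanol | C=C(C)[C@@H]1Cc2cc(CO)ccc2O1 | intermediate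
10 | ethyl 2-(diphenoxyphosphoryl)acetate | CCOC(=O)CP(=O)(Oc1ccccc1)Oc1ccccc1 | starting material
11 | ethyl bromoacetate | CCOC(=O)CBr | starting material
12 | diethyl 2-(diphenoxyphosphoryl)butanedioate (racemic) | CCOC(=O)CC(C(=O)OCC)P(=O)(Oc1ccccc1)Oc1ccccc1 | intermediate
13 | hexanal | CCCCCC=O | starting material
14 | diethyl (2Z)-2-hexylidenebutanedioate | CCOC(=O)C/C(=C/CCCCC)C(=O)OCC | intermediate
15 | diethyl (2Z)-2-hexylidene-3-methylbutanedioate (racemic) | CCOC(=O)C(C)/C(=C/CCCCC)C(=O)OCC | intermediate
16 | (2Z)-2-hexylidene-3-methylbutanedioic acid (racemic) | OC(=O)C(C)/C(=C/CCCCC)C(=O)O | intermediate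
17 | (3Z)-3-hexylidene-4-methyloxolane-2,5-dione (racemic) | CC1/C(=C/CCCCC)C(=O)OC1=O | intermediate
18 | (2Z)-2-[(2R)-1-oxo-1-{[(2S)-2-(prop-1-en-2-yl)-2,3-dihydro-1-benzofuran-5-yl]methoxy}propan-2-yl]oct-2-enoic acid (CNP0186066.2) | C=C(C)[C@@H]1Cc2cc(COC(=O)[C@H](C)/C(=C/CCCCC)C(=O)O)ccc2O1 | target

## Step count and risks

Total step count: 12. Longest linear sequence: 7 (steps 1–6, then step 12); the acid branch (steps 7–11) is 5 steps and joins at step 12.

Three steps most likely to fail:

1. Step 12 (the new reaction). The risks are the level and sense of selectivity at C3, racemisation that is too slow, loss of the Z geometry in the dienolate, and drift of 17 to 2-hexyl-3-methylmaleic anhydride. The fallback uses known chemistry and sets out from alcohol 9 and anhydride 17 (one equivalent each). The anhydride is opened without stereocontrol (DMAP cat., CH2Cl2, 0 °C), which for alkylidenesuccinic anhydrides is known to occur at the non-conjugated carbonyl. This gives 18 together with its C3 epimer (2Z)-2-[(2S)-1-oxo-1-{[(2S)-2-(prop-1-en-2-yl)-2,3-dihydro-1-benzofuran-5-yl]methoxy}propan-2-yl]oct-2-enoic acid F1 as a roughly 1:1 pair of diastereomers. They are separated by preparative HPLC on a polysaccharide chiral stationary phase, and the route is rejoined at 18 (at most half of the material is kept).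

2. Step 5 (dehydration). Elimination toward the ring carbon would give the isopropylidene enol ether, and from it 2-isopropylbenzofuran, with loss of the stereocentre. The fallback sets out from epoxide 5 and installs the isopropenyl group before the ring is closed. TMSOTf/DBU in toluene isomerises the epoxide to the allylic silyl ether methyl 4-[(tert-butyldimethylsilyl)oxy]-3-{(2R)-3-methyl-2-[(trimethylsilyl)oxy]but-3-en-1-yl}benzoate F2, with the C–O bond of the stereocentre untouched. Bu4NF removes both silyl groups to give methyl 4-hydroxy-3-[(2R)-2-hydroxy-3-methylbut-3-en-1-yl]benzoate F3. An intramolecular Mitsunobu etherification (PPh3, DIAD, THF) then closes the dihydrofuran ring with inversion, and the route is rejoined at 8 (this replaces steps 4 and 5 and is one step longer).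

3. Step 9 (C3 methylation). The risks are dialkylation, Claisen-type self-condensation, and loss of Z geometry in the ester dienolate. The fallback sets out from diester 14 and alkylates a carboxylate dianion instead of an ester enolate. One equivalent of LiOH (THF/H2O, 0 °C) cleaves only the saturated ester to give (3Z)-3-(ethoxycarbonyl)non-3-enoic acid F4. Its dianion (LiN(i-Pr)2, 2.2 equiv, THF, −78 °C) is methylated with MeI at the acid α-carbon to give (3Z)-3-(ethoxycarbonyl)-2-methylnon-3-enoic acid F5. Hydrolysis of the remaining conjugated ester with LiOH rejoins the route at 16 (this replaces steps 9 and 10).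

Further compounds
F1 | step 12 | (2Z)-2-[(2S)-1-oxo-1-{[(2S)-2-(prop-1-en-2-yl)-2,3-dihydro-1-benzofuran-5-yl]methoxy}propan-2-yl]oct-2-enoic acid | C=C(C)[C@@H]1Cc2cc(COC(=O)[C@@H](C)/C(=C/CCCCC)C(=O)O)ccc2O1
F2 | step 5 | methyl 4-[(tert-butyldimethylsilyl)oxy]-3-{(2R)-3-methyl-2-[(trimethylsilyl)oxy]but-3-en-1-yl}benzoate | COC(=O)c1ccc(O[Si](C)(C)C(C)(C)C)c(C[C@@H](O[Si](C)(C)C)C(C)=C)c1
F3 | step 5 | methyl 4-hydroxy-3-[(2R)-2-hydroxy-3-methylbut-3-en-1-yl]benzoate | COC(=O)c1ccc(O)c(C[C@@H](O)C(C)=C)c1
F4 | step 9 | (3Z)-3-(ethoxycarbonyl)non-3-enoic acid | OC(=O)C/C(=C/CCCCC)C(=O)OCC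
F5 | step 9 | (3Z)-3-(ethoxycarbonyl)-2-methylnon-3-enoic acid (racemic) | OC(=O)C(C)/C(=C/CCCCC)C(=O)OCC
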